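**Retrosynthetic overview**
1. Target 16 ⇐ [4+2] addition of singlet oxygen to the cis-fused bicyclo[4.2.0]octa-2,4-diene 15, on the face anti to the cyclobutane; 15 ⇐ chiral-phase resolution of racemate 14.
2. 14 ⇐ thermal 8π (conrotatory) / 6π (disrotatory) cascade of the (2E,4Z,6Z,8E)-tetraene 12, made by Wittig reaction of Z-dienone 11 with the tiglyl ylide 10.
3. Key C–C bond: 11 (stored as its 2H-pyran valence tautomer 7) ⇐ C6-magnesiated α-methoxy-γ-pyranone 6 (a nucleophile at a carbon that is normally an electrophilic vinylogous acyl carbon) + C2 of 2,4,6-trimethylpyrylium; ring opening of the 2H-pyran fixes the Z alkene.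
4. Pyranone 4 ⇐ methyl 2-methyl-3-oxopentanoate + methyl formate, then O-methylation.
5. Ring order: pyranone → (transient 2H-pyran) → cyclooctatriene → cyclobutane/cyclohexadiene → 1,2-dioxine bridge.

Assumption: the 8π/6π cascade of an achiral tetraene is inherently racemic, so the single enantiomer is taken by chiral-phase SFC of diene 14 (step 6), with absolute configuration assigned by VCD/ECD against calculation.

**Step 1**
Reactants: 1 methyl 2-methyl-3-oxopentanoate
Product: 3 4-hydroxy-3,5-dimethyl-2H-pyran-2-one, via formyl keto ester 2 (not isolated)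
Conditions: LDA (3.2 equiv), THF, −78 → 0 °C; HCO2Me, −78 → 0 °C; aq HCl; then DBU (0.2 equiv), PhMe, 60 °C
Reagents that add atoms: methyl formate, COC=O
Why: Claisen-type γ-formylation of the β-keto ester dianion (Weiler dianion acylation) gives the 5-formyl tricarbonyl 2, whose chelated Z-enol lactonises onto the ester to the 6-unsubstituted 4-hydroxy-2-pyranone; no stereocentre survives.

**Step 2**
Reactants: 3 4-hydroxy-3,5-dimethyl-2H-pyran-2-one
Product: 4 2-methoxy-3,5-dimethyl-4H-pyran-4-one
Conditions: MeOTf (1.2 equiv), CH2Cl2, 0 → 23 °C; then aq NaHCO3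
Reagents that add atoms: methyl trifluoromethanesulfonate, COS(=O)(=O)C(F)(F)F
Why: O-alkylation of an ambident hydroxypyranone with a hard methylating agent under neutral conditions occurs at the basic lactone carbonyl oxygen, giving the α-methoxy-γ-pyranone after loss of the proton.

**Step 3**
Reactants: 4 2-methoxy-3,5-dimethyl-4H-pyran-4-one; 5 2,4,6-trimethylpyrylium tetrafluoroborate
Product: 7 rac-2-methoxy-3,5-dimethyl-6-(2,4,6-trimethyl-2H-pyran-2-yl)-4H-pyran-4-one, via pyranonylmagnesium chloride 6 (not isolated)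
Conditions: TMPMgCl·LiCl (1.1 equiv), THF, −40 °C; then cannulated into 5 (1.5 equiv), THF, −78 → 0 °C; pH 7 buffer, basic Al2O3
Reagents that add atoms: none
Why: Proposed new method: TMP-amide magnesiation of the only ring C–H (C6, α to the ring oxygen; closest known type: TMPMgCl·LiCl/TMPZnCl·LiCl metalation of chromones and 4-pyranones) converts the natively electrophilic vinylogous-acyl carbon into an α-alkoxyvinyl (acyl-anion-type) nucleophile, which adds as a hard organomagnesium to the α-carbon of the pyrylium cation (closest known type: RMgX + 2,4,6-trimethylpyrylium → 2,2-disubstituted 2H-pyrans), joining two acyl-level electrophilic carbons; the former ring C4=C5 bond of 7 is necessarily cis for the oxa-6π ring opening used in step 5, and the new C2 stereocentre is racemic and lost on ring opening.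

**Step 4**
Reactants: 8 (2E)-2-methylbut-2-en-1-ol
Product: 9 [(2E)-2-methylbut-2-en-1-yl]triphenylphosphonium bromide
Conditions: PPh3·HBr (1.0 equiv), MeCN, 23 → 50 °C
Reagents that add atoms: triphenylphosphine hydrobromide, [Br-].[PH+](c1ccccc1)(c1ccccc1)c1ccccc1
Why: Phosphonium salt formation from an allylic alcohol: the protonated primary alcohol is displaced by PPh3 at the unhindered CH2 terminus, which keeps the E trisubstituted alkene.

**Step 5**
Reactants: 7 rac-2-methoxy-3,5-dimethyl-6-(2,4,6-trimethyl-2H-pyran-2-yl)-4H-pyran-4-one; 9 [(2E)-2-methylbut-2-en-1-yl]triphenylphosphonium bromide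
Product: 14 rac-2-methoxy-3,5-dimethyl-6-[(1R*,6R*,7S*,8R*)-1,3,5,7,8-pentamethylbicyclo[4.2.0]octa-2,4-dien-7-yl]-4H-pyran-4-one, via ylide 10 (not isolated), via Z-dienone 11 (not isolated), via tetraene 12 (not isolated), via cyclooctatriene 13 (not isolated)
Conditions: 9 (1.3 equiv), NaHMDS (1.25 equiv), THF, −78 → 0 °C; then 7, 0 → 45 °C, Ar, dark; then I2 (3 mol %), PhMe, white light, 23 °C
Reagents that add atoms: none
Why: Wittig olefination traps the (3Z,5E)-dienone tautomer 11 that 7 reaches by reversible oxa-6π ring opening (Curtin–Hammett), the (2E,4Z,6Z,8E)-tetraene 12 closes by thermal conrotatory 8π electrocyclisation (outside groups pyranonyl and 8-CH3 become trans) and disrotatory 6π electrocyclisation to the cis-fused bicycle with 7-CH3 and 8-CH3 on the face of the ring-fusion H/CH3, and iodine-catalysed alkene isomerisation feeds any 6E-tetraene back into the same irreversible cascade; all four stereocentres are set here in relative terms (racemic).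

**Step 6**
Reactants: 14 rac-2-methoxy-3,5-dimethyl-6-[(1R*,6R*,7S*,8R*)-1,3,5,7,8-pentamethylbicyclo[4.2.0]octa-2,4-dien-7-yl]-4H-pyran-4-one
Product: 15 2-methoxy-3,5-dimethyl-6-[(1R,6R,7S,8R)-1,3,5,7,8-pentamethylbicyclo[4.2.0]octa-2,4-dien-7-yl]-4H-pyran-4-one
Conditions: preparative SFC, Chiralpak AD-H (amylose tris(3,5-dimethylphenylcarbamate)), CO2/MeOH, 35 °C
Reagents that add atoms: none
Why: Chromatographic resolution on a chiral stationary phase separates the two antipodes (the (1R,6R,7S,8R) one identified by VCD/ECD), and the diene cannot racemise afterwards because retro-8π opening is far too slow at ambient temperature.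

**Step 7**
Reactants: 15 2-methoxy-3,5-dimethyl-6-[(1R,6R,7S,8R)-1,3,5,7,8-pentamethylbicyclo[4.2.0]octa-2,4-dien-7-yl]-4H-pyran-4-one
Product: 16 2-methoxy-3,5-dimethyl-6-[(1S,2R,3S,4R,5R,6R)-1,3,4,5,10-pentamethyl-7,8-dioxatricyclo[4.2.2.0^{2,5}]dec-9-en-3-yl]-4H-pyran-4-one (CNP0183511.1)
Conditions: O2, methylene blue (1 mol %), white LED, CH2Cl2, 0 °C
Reagents that add atoms: dioxygen (as singlet oxygen), O=O
Why: Photosensitised [4+2] cycloaddition of singlet oxygen to the s-cis ring diene takes place on the convex face anti to the cyclobutane (the face carrying the ring-fusion H and CH3), which sets the two C–O stereocentres (C1 S, C6 R) relative to the resolved ones; the pyranone and the remaining trisubstituted alkene are inert.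

**Compound list**
1 | methyl 2-methyl-3-oxopentanoate (racemic) | CCC(=O)C(C)C(=O)OC | starting material
2 | methyl 2,4-dimethyl-3,5-dioxopentanoate (formyl keto ester, enol/stereoisomer mixture) | COC(=O)C(C)C(=O)C(C)C=O | intermediate
3 | 4-hydroxy-3,5-dimethyl-2H-pyran-2-one | CC1=COC(=O)C(C)=C1O | intermediate
4 | 2-methoxy-3,5-dimethyl-4H-pyran-4-one | COc1occ(C)c(=O)c1C | intermediate
5 | 2,4,6-trimethylpyrylium tetrafluoroborate | Cc1cc(C)[o+]c(C)c1.F[B-](F)(F)F | starting material
6 | (6-methoxy-3,5-dimethyl-4-oxo-4H-pyran-2-yl)magnesium chloride (LiCl complex) | COc1oc([Mg]Cl)c(C)c(=O)c1C | intermediate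
7 | rac-2-methoxy-3,5-dimethyl-6-(2,4,6-trimethyl-2H-pyran-2-yl)-4H-pyran-4-one (C2 configurationally labile) | COc1oc(C2(C)C=C(C)C=C(C)O2)c(C)c(=O)c1C | intermediate
8 | (2E)-2-methylbut-2-en-1-ol | C/C=C(\C)CO | starting material
9 | [(2E)-2-methylbut-2-en-1-yl]triphenylphosphonium bromide | C/C=C(\C)C[P+](c1ccccc1)(c1ccccc1)c1ccccc1.[Br-] | intermediate
10 | [(2E)-2-methylbut-2-en-1-ylidene]triphenyl-λ5-phosphane | C/C=C(\C)C=P(c1ccccc1)(c1ccccc1)c1ccccc1 | intermediate
11 | (3Z,5E)-6-(6-methoxy-3,5-dimethyl-4-oxo-4H-pyran-2-yl)-4-methylhepta-3,5-dien-2-one | CC(=O)/C=C(/C)\C=C(/C)c1oc(OC)c(C)c(=O)c1C | intermediate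
12 | 2-methoxy-3,5-dimethyl-6-[(2E,4Z,6Z,8E)-4,6,8-trimethyldeca-2,4,6,8-tetraen-2-yl]-4H-pyran-4-one | C/C=C(\C)/C=C(/C)\C=C(\C)/C=C(\C)c1oc(OC)c(C)c(=O)c1C | intermediate
13 | rac-2-methoxy-3,5-dimethyl-6-[(1R*,8R*)-1,3,5,7,8-pentamethylcycloocta-2,4,6-trien-1-yl]-4H-pyran-4-one (pyranonyl and 8-CH3 trans; racemate, one enantiomer drawn) | COc1oc([C@@]2(C)[C@H](C)/C(C)=C\C(C)=C/C(C)=C\2)c(C)c(=O)c1C | intermediate
14 | rac-2-methoxy-3,5-dimethyl-6-[(1R*,6R*,7S*,8R*)-1,3,5,7,8-pentamethylbicyclo[4.2.0]octa-2,4-dien-7-yl]-4H-pyran-4-one (racemate, one enantiomer drawn) | COc1oc([C@@]2(C)[C@H](C)[C@@]3(C)C=C(C)C=C(C)[C@@H]23)c(C)c(=O)c1C | intermediate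
15 | 2-methoxy-3,5-dimethyl-6-[(1R,6R,7S,8R)-1,3,5,7,8-pentamethylbicyclo[4.2.0]octa-2,4-dien-7-yl]-4H-pyran-4-one | COc1oc([C@@]2(C)[C@H](C)[C@@]3(C)C=C(C)C=C(C)[C@@H]23)c(C)c(=O)c1C | intermediate
16 | 2-methoxy-3,5-dimethyl-6-[(1S,2R,3S,4R,5R,6R)-1,3,4,5,10-pentamethyl-7,8-dioxatricyclo[4.2.2.0^{2,5}]dec-9-en-3-yl]-4H-pyran-4-one | COc1oc([C@@]2(C)[C@H](C)[C@@]3(C)[C@@H]4OO[C@@](C)(C=C4C)[C@@H]23)c(C)c(=O)c1C | target

**Totals and risks**
Total steps: 7. Longest linear sequence: 6 (steps 1, 2, 3, 5, 6, 7; step 4 is a one-step side branch).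

Step 3 is the most likely to fail. The basic organomagnesium may deprotonate the acidic pyrylium methyl groups or attack C4 instead of C2. The fallback sets out from 4 (through 6) and avoids the pyrylium altogether. Reagent 6 is added to the ketone of commercial 4-methoxypent-3-en-2-one, and acidic work-up (enol ether hydrolysis, loss of water) gives the enone (3E)-4-(6-methoxy-3,5-dimethyl-4-oxo-4H-pyran-2-yl)pent-3-en-2-one F1. The lithium enolate of acetone (THF, −78 °C) adds 1,2 to F1 to give the aldol (5E)-4-hydroxy-6-(6-methoxy-3,5-dimethyl-4-oxo-4H-pyran-2-yl)-4-methylhept-5-en-2-one F2. Dehydration (cat. TsOH, PhH, 60 °C) gives 11 as a 3E/3Z mixture. The 3Z part closes to 7, and 365 nm irradiation drives the 3E part there as well (E→Z isomerisation, then oxa-6π closure). The fallback comes back to the route at 7.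

Step 5 is second. The Wittig reaction on a methyl ketone gives little control of the new C6=C7 geometry, the reactive dienone is only the minor tautomer of 7, and the iodine funnel may leak into other cascade diastereomers. The fallback sets out from 7 and fixes the geometry at an isolable stage. Stork–Zhao olefination (Ph3P=CHI from (iodomethyl)triphenylphosphonium iodide/NaHMDS, THF, −78 °C) gives 6-[(2E,4Z,6Z)-7-iodo-4,6-dimethylhepta-2,4,6-trien-2-yl]-2-methoxy-3,5-dimethyl-4H-pyran-4-one F3, whose 6Z isomer is purified by chromatography. Suzuki–Miyaura coupling of F3 with commercial (Z)-2-(but-2-en-2-yl)-4,4,5,5-tetramethyl-1,3,2-dioxaborolane (C/C=C(\C)B1OC(C)(C)C(C)(C)O1; Pd(PPh3)4, aq K3PO4, THF, 23 °C) gives tetraene 12. The fallback comes back to the route at 12, which cyclises to 14 as before.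

Step 1 is third. Formylation of the dianion can stall by proton transfer to the more acidic product, and the 6-unsubstituted pyranone is sensitive. The fallback sets out from 1 and uses neutral condensation chemistry. Heating 1 with tert-butoxybis(dimethylamino)methane (neat, 80 °C) condenses the only CH2 group to the enaminone methyl (4E)-5-(dimethylamino)-2,4-dimethyl-3-oxopent-4-enoate F4. Aqueous AcOH/TFA (60 °C) hydrolyses the vinylogous amide of F4 and lactonises the resulting enol. The fallback comes back to the route at 3.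

**Further compounds**
F1 | step 3 | (3E)-4-(6-methoxy-3,5-dimethyl-4-oxo-4H-pyran-2-yl)pent-3-en-2-one | CC(=O)/C=C(\C)c1oc(OC)c(C)c(=O)c1C
F2 | step 3 | (5E)-4-hydroxy-6-(6-methoxy-3,5-dimethyl-4-oxo-4H-pyran-2-yl)-4-methylhept-5-en-2-one (racemic) | CC(=O)CC(C)(O)/C=C(\C)c1oc(OC)c(C)c(=O)c1C
F3 | step 5 | 6-[(2E,4Z,6Z)-7-iodo-4,6-dimethylhepta-2,4,6-trien-2-yl]-2-methoxy-3,5-dimethyl-4H-pyran-4-one | I/C=C(/C)\C=C(\C)/C=C(\C)c1oc(OC)c(C)c(=O)c1C
F4 | step 1 | methyl (4E)-5-(dimethylamino)-2,4-dimethyl-3-oxopent-4-enoate | CN(C)/C=C(\C)C(=O)C(C)C(=O)OC
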